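The isochromanone is cut at C4–C4a and C1–C8a, so that lactone carbons C1 and C4 arrive together as the two ends of an ester-derived two-carbon unit. The key step adds the ketene silyl acetal of a (3R)-3-silyloxy ester across 3-methoxybenzyne: one operation forges both aryl–carbon bonds as a benzocyclobutenone acetal, exploiting the contiguous C8(oxygen)–C8a–C4a pattern of the benzene ring, in which the C8 oxygen steers C1 onto C8a. The precursors are 2-iodo-3-methoxyphenyl triflate and a C18 acetal whose C3 stereocentre is set earlier by asymmetric hydrogenation; afterwards the strained ring opens thermally and the C3 hydroxyl closes the lactone ring.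

Key step: step 11

Remark: atoms are numbered as in isochroman-1-one (C1 carbonyl, O2, C3, C4, C4a, C5–C8, C8a); the target is read as 3R with an E side-chain alkene, and in the four-membered-ring compounds the methoxy group sits on the arene carbon next to the fusion carbon that carries the acetal or carbonyl carbon (position 5 in the bicyclo[4.2.0] numbering used below).

Step 1
Reactants: 1 3-methoxyphenol
Product: 2 1-methoxy-3-(methoxymethoxy)benzene
Conditions: MOMCl, i-Pr2NEt, CH2Cl2, 0 °C to rt
Reagents that add atoms: chloromethyl methyl ether, COCCl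
Why: O-alkylation of the phenol (methoxymethyl ether formation) installs a group that protects the oxygen and later cooperates in directing metalation; no stereocentre is formed.

Step 2
Reactants: 2 1-methoxy-3-(methoxymethoxy)benzene
Product: 4 2-iodo-1-methoxy-3-(methoxymethoxy)benzene, via aryllithium 3 (not isolated)
Conditions: n-BuLi, THF, 0 °C; then I2, −78 °C to rt; aq. Na2S2O3
Reagents that add atoms: iodine, II
Why: Directed ortho-metalation: both ether oxygens coordinate n-BuLi and acidify the shared ortho position, so lithiation should occur only at C2 and iodinolysis of aryllithium 3 fixes iodine between the two oxygens, a position that electrophilic iodination of the free phenol would not be expected to favour.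

Step 3
Reactants: 4 2-iodo-1-methoxy-3-(methoxymethoxy)benzene
Product: 5 2-iodo-3-methoxyphenol
Conditions: HCl (cat.), MeOH, 50 °C
Reagents that add atoms: none
Why: Acid-catalysed acetal exchange (methanolysis of the methoxymethyl ether) frees the phenol under conditions that leave the aryl iodide and the methyl ether alone.

Step 4
Reactants: 5 2-iodo-3-methoxyphenol
Product: 6 2-iodo-3-methoxyphenyl trifluoromethanesulfonate
Conditions: Tf2O, pyridine, CH2Cl2, 0 °C
Reagents that add atoms: trifluoromethanesulfonic anhydride, O=S(=O)(OS(=O)(=O)C(F)(F)F)C(F)(F)F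
Why: O-Sulfonylation of a phenol with triflic anhydride and pyridine is general and gives the ortho-iodoaryl triflate that serves as the aryne source.

Step 5
Reactants: 7 1-decyne; 8 6-bromohexanoic acid
Product: 10 hexadec-7-ynoic acid, via lithium dec-1-yn-1-ide 9 (not isolated)
Conditions: 7 (2.2 equiv), n-BuLi (2.1 equiv), THF–HMPA (or DMPU), −78 to 0 °C; then 8, 0 °C to rt; aq. HCl
Reagents that add atoms: none
Why: SN2 alkylation of an alkynyllithium by a primary bromide in a dipolar cosolvent; the first equivalent of 9 turns the acid into its unreactive lithium carboxylate and the second displaces bromide, so no protecting group is needed.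

Step 6
Reactants: 10 hexadec-7-ynoic acid
Product: 11 (7E)-hexadec-7-enoic acid
Conditions: Na, NH3(l)/THF, −33 °C; NH4Cl; aq. HCl
Reagents that add atoms: none
Why: Dissolving-metal (Birch-type) reduction of an internal alkyne passes through the trans-vinyl radical and anion and should give the E-alkene only, while the carboxylate resists solvated electrons.

Step 7
Reactants: 11 (7E)-hexadec-7-enoic acid; 12 potassium methyl malonate
Product: 14 methyl (9E)-3-oxooctadec-9-enoate, via acyl imidazole 13 (not isolated)
Conditions: CDI, THF, rt; then 12, MgCl2, THF, rt to 45 °C; aq. HCl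
Reagents that add atoms: none
Why: Masamune–Brooks homologation: acyl imidazole 13 C-acylates the magnesium enolate of the malonate half-ester and decarboxylation on acidification gives the β-keto ester without touching the alkene.

Step 8
Reactants: 14 methyl (9E)-3-oxooctadec-9-enoate
Product: 15 methyl (3R,9E)-3-hydroxyoctadec-9-enoate
Conditions: RuCl2[(R)-BINAP] (0.5 mol%), H2 (10 atm), MeOH, 50 °C
Reagents that add atoms: none
Why: Noyori asymmetric hydrogenation: the chelating β-keto ester is reduced on the ketone face dictated by the (R)-BINAP ligand, which for 3-oxoalkanoates gives the 3R alcohol (the C3 stereocentre of the target), and the remote unfunctionalised internal alkene offers this catalyst no handle and should survive.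

Step 9
Reactants: 15 methyl (3R,9E)-3-hydroxyoctadec-9-enoate
Product: 16 methyl (3R,9E)-3-{[tert-butyl(dimethyl)silyl]oxy}octadec-9-enoate
Conditions: TBSCl, imidazole, DMF, rt
Reagents that add atoms: tert-butyldimethylsilyl chloride, CC(C)(C)[Si](C)(C)Cl
Why: Standard silylation of a secondary alcohol masks the hydroxyl for the enolisation and aryne steps without touching the stereocentre.

Step 10
Reactants: 16 methyl (3R,9E)-3-{[tert-butyl(dimethyl)silyl]oxy}octadec-9-enoate
Product: 18 tert-butyl{[(3R,9E)-3-{[tert-butyl(dimethyl)silyl]oxy}-1-methoxyoctadeca-1,9-dien-1-yl]oxy}dimethylsilane (ketene methyl silyl acetal; C1=C2 geometry mixed), via lithium enolate 17 (not isolated)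
Conditions: LiN(i-Pr)2, THF, −78 °C; then TBSCl, HMPA, −78 to 0 °C; pentane, cold aq. NaHCO3 wash; used crude
Reagents that add atoms: tert-butyldimethylsilyl chloride, CC(C)(C)[Si](C)(C)Cl
Why: Kinetic ester enolisation and O-silylation of lithium enolate 17 (silyl ketene acetal formation) at −78 °C, where β-elimination of the silyloxy group is slow; the enol ether geometry is immaterial and C3 is not an acidic position.

Step 11
Reactants: 6 2-iodo-3-methoxyphenyl trifluoromethanesulfonate; 18 ketene methyl silyl acetal
Product: 22 tert-butyl{[(1R,7E)-1-(7-{[tert-butyl(dimethyl)silyl]oxy}-5,7-dimethoxybicyclo[4.2.0]octa-1,3,5-trien-8-yl)hexadec-7-en-1-yl]oxy}dimethylsilane (benzocyclobutenone methyl silyl acetal; C7/C8 diastereomer mixture), via aryllithium 19 (not isolated), via 3-methoxybenzyne 20 (not isolated), via aryl anion–oxocarbenium zwitterion 21 (not isolated)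
Conditions: 18 (1.5 equiv), n-BuLi (hexane, slow addition), THF, −78 °C; pH 7 buffer (surplus 18 returns as ester 16)
Reagents that add atoms: none
Why: Iodine–lithium exchange on 6 gives aryllithium 19, which expels lithium triflate to form 3-methoxybenzyne 20; the electron-rich C2 of acetal 18 then adds to the aryne carbon remote from the methoxy group, and the aryl anion of zwitterion 21, now ortho to oxygen, collapses onto the silyloxycarbenium carbon. The closest known reaction type is the formal [2+2] cycloaddition of 3-alkoxybenzynes, released from 2-iodoaryl triflates by n-BuLi, with ketene silyl acetals to give benzocyclobutenone acetals. The four-membered ring closes stepwise by 4-exo-trig attack of the aryl carbanion on the oxocarbenium carbon, which forms the C1–C8a bond after the C4–C4a bond. The two new stereocentres (benzylic C8 and acetal C7 of the bicycle) are formed without control and need none, because C7 becomes the carbonyl carbon and C8 the C4 methylene, while the C3 stereocentre of 18 is a spectator. The step needs regioselectivity, which the inductively withdrawing methoxy group secures by polarising the aryne so that negative charge develops next to oxygen, and chemoselectivity, which rests on exchange at iodine being far faster at −78 °C than attack of n-BuLi on the triflate sulfur, the acetal or the isolated alkene.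

Step 12
Reactants: 22 benzocyclobutenone methyl silyl acetal
Product: 23 8-[(1R,7E)-1-hydroxyhexadec-7-en-1-yl]-5-methoxybicyclo[4.2.0]octa-1,3,5-trien-7-one (C8 epimer mixture)
Conditions: 48% aq. HF, MeCN, 0 °C to rt
Reagents that add atoms: none
Why: Aqueous HF desilylation cleaves both Si–O bonds, so the hemiacetal collapses to the strained ketone with loss of methanol and the C3 alcohol is freed, under acidic conditions that avoid base-induced retro-aldol or nucleophilic cleavage of the four-membered ring.

Step 13
Reactants: 23 8-[(1R,7E)-1-hydroxyhexadec-7-en-1-yl]-5-methoxybicyclo[4.2.0]octa-1,3,5-trien-7-one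
Product: 25 (3R)-8-methoxy-3-[(6E)-pentadec-6-en-1-yl]-3,4-dihydro-1H-isochromen-1-one, via o-quinoid ketene 24 (not isolated)
Conditions: o-xylene (0.01 M, degassed), 140 °C
Reagents that add atoms: none
Why: Thermal 4π-electrocyclic opening of the benzocyclobutenone is reversible and gives o-quinoid ketene 24, and whenever the carbinol-bearing carbon has rotated toward the ketene the C3 hydroxyl adds to the ketene carbon C1 through a six-membered transition state with rearomatisation (ketene trapping by an alcohol), closing the lactone with retention at C3 because no bond to that carbon is broken.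

Step 14
Reactants: 25 (3R)-8-methoxy-3-[(6E)-pentadec-6-en-1-yl]-3,4-dihydro-1H-isochromen-1-one
Product: 26 (3R)-8-hydroxy-3-[(6E)-pentadec-6-en-1-yl]-3,4-dihydro-1H-isochromen-1-one
Conditions: BCl3 (1 M in CH2Cl2), CH2Cl2, −78 to 0 °C; aq. NaHCO3
Reagents that add atoms: none
Why: Chelation-assisted aryl methyl ether cleavage: BCl3 binds the lactone carbonyl and the peri methoxy oxygen and chloride removes the methyl group, a mild demethylation that should spare the lactone, the C3 stereocentre and the isolated E-alkene.

Compound list

1 | 3-methoxyphenol | COc1cccc(O)c1 | starting material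
2 | 1-methoxy-3-(methoxymethoxy)benzene | COCOc1cccc(OC)c1 | intermediate
3 | [2-methoxy-6-(methoxymethoxy)phenyl]lithium | [Li]c1c(OC)cccc1OCOC | intermediate
4 | 2-iodo-1-methoxy-3-(methoxymethoxy)benzene | COCOc1cccc(OC)c1I | intermediate
5 | 2-iodo-3-methoxyphenol | COc1cccc(O)c1I | intermediate
6 | 2-iodo-3-methoxyphenyl trifluoromethanesulfonate | COc1cccc(OS(=O)(=O)C(F)(F)F)c1I | intermediate
7 | 1-decyne | C#CCCCCCCCC | starting material
8 | 6-bromohexanoic acid | OC(=O)CCCCCBr | starting material
9 | lithium dec-1-yn-1-ide | [Li]C#CCCCCCCCC | intermediate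
10 | hexadec-7-ynoic acid | CCCCCCCCC#CCCCCCC(=O)O | intermediate
11 | (7E)-hexadec-7-enoic acid | CCCCCCCC/C=C/CCCCCC(=O)O | intermediate
12 | potassium methyl malonate (potassium 3-methoxy-3-oxopropanoate) | [K+].[O-]C(=O)CC(=O)OC | starting material
13 | (7E)-1-(1H-imidazol-1-yl)hexadec-7-en-1-one | CCCCCCCC/C=C/CCCCCC(=O)n1ccnc1 | intermediate
14 | methyl (9E)-3-oxooctadec-9-enoate | CCCCCCCC/C=C/CCCCCC(=O)CC(=O)OC | intermediate
15 | methyl (3R,9E)-3-hydroxyoctadec-9-enoate | CCCCCCCC/C=C/CCCCC[C@@H](O)CC(=O)OC | intermediate
16 | methyl (3R,9E)-3-{[tert-butyl(dimethyl)silyl]oxy}octadec-9-enoate | CCCCCCCC/C=C/CCCCC[C@@H](O[Si](C)(C)C(C)(C)C)CC(=O)OC | intermediate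
17 | lithium (3R,9E)-3-{[tert-butyl(dimethyl)silyl]oxy}-1-methoxyoctadeca-1,9-dien-1-olate | CCCCCCCC/C=C/CCCCC[C@@H](O[Si](C)(C)C(C)(C)C)C=C(OC)O[Li] | intermediate
18 | tert-butyl{[(3R,9E)-3-{[tert-butyl(dimethyl)silyl]oxy}-1-methoxyoctadeca-1,9-dien-1-yl]oxy}dimethylsilane (ketene methyl silyl acetal of 16, C1=C2 geometry mixed) | CCCCCCCC/C=C/CCCCC[C@@H](O[Si](C)(C)C(C)(C)C)C=C(OC)O[Si](C)(C)C(C)(C)C | intermediate
19 | [2-methoxy-6-(trifluoromethanesulfonyloxy)phenyl]lithium | COc1cccc(OS(=O)(=O)C(F)(F)F)c1[Li] | intermediate
20 | 3-methoxybenzyne (3-methoxy-1,2-didehydrobenzene) | COC1=CC=CC#C1 | intermediate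
21 | zwitterion from addition of C2 of 18 to the aryne carbon remote from OMe: aryl carbanion ortho to OMe, methoxy(silyloxy)carbenium on the side chain (benzylic centre unassigned) | CCCCCCCC/C=C/CCCCC[C@@H](O[Si](C)(C)C(C)(C)C)C(c1cccc(OC)[c-]1)C(OC)=[O+][Si](C)(C)C(C)(C)C | intermediate
22 | tert-butyl{[(1R,7E)-1-(7-{[tert-butyl(dimethyl)silyl]oxy}-5,7-dimethoxybicyclo[4.2.0]octa-1,3,5-trien-8-yl)hexadec-7-en-1-yl]oxy}dimethylsilane (mixture at C7 and C8 of the bicycle) | CCCCCCCC/C=C/CCCCC[C@@H](O[Si](C)(C)C(C)(C)C)C1c2cccc(OC)c2C1(OC)O[Si](C)(C)C(C)(C)C | intermediate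
23 | 8-[(1R,7E)-1-hydroxyhexadec-7-en-1-yl]-5-methoxybicyclo[4.2.0]octa-1,3,5-trien-7-one (mixture at C8) | CCCCCCCC/C=C/CCCCC[C@@H](O)C1c2cccc(OC)c2C1=O | intermediate
24 | {6-[(2R,8E)-2-hydroxyheptadec-8-en-1-ylidene]-2-methoxycyclohexa-2,4-dien-1-ylidene}methanone (o-quinoid ketene, exocyclic alkene geometry unassigned) | CCCCCCCC/C=C/CCCCC[C@@H](O)C=C1C=CC=C(OC)C1=C=O | intermediate
25 | (3R)-8-methoxy-3-[(6E)-pentadec-6-en-1-yl]-3,4-dihydro-1H-isochromen-1-one | CCCCCCCC/C=C/CCCCC[C@@H]1Cc2cccc(OC)c2C(=O)O1 | intermediate
26 | (3R)-8-hydroxy-3-[(6E)-pentadec-6-en-1-yl]-3,4-dihydro-1H-isochromen-1-one | CCCCCCCC/C=C/CCCCC[C@@H]1Cc2cccc(O)c2C(=O)O1 | target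

Total step count: 14. Longest linear sequence: 10 steps (steps 5 to 14, from 1-decyne 7 and 6-bromohexanoic acid 8); the aryne source 6 is made in a four-step side branch.

Steps most likely to fail

Step 11 (key step). The aryne may be consumed by n-BuLi or by self-reaction faster than the hindered, β-branched ketene acetal can add, or the acetal may be lost by protonation before the aryne is released. The fallback leaves the route at 16 and rejoins it at 25; it attaches the arene by decarboxylative sp3–sp2 coupling instead of by cycloaddition. Ester 16 is saponified (LiOH, THF/H2O, rt) to (3R,9E)-3-silyloxy acid F1, which N-hydroxyphthalimide and N,N'-diisopropylcarbodiimide (cat. DMAP, CH2Cl2) convert into redox-active ester F2. Nickel-catalysed reductive decarboxylative arylation of F2 with purchased methyl 2-iodo-6-methoxybenzoate (NiBr2(dme) cat., 4,4'-di-tert-butyl-2,2'-bipyridine, Zn powder, DMA, rt) should give methyl benzoate F3, in which the former ester α-carbon is bonded to the arene and the arene ester supplies C1. Bu4NF in THF then frees alkoxide F4, which closes onto the neighbouring ester to give 25. The stereocentre is never adjacent to a reacting centre that could invert it.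

Step 13. Conrotatory opening may turn the carbinol-bearing substituent outward, so that the hydroxyl cannot reach the ketene and the ketene is lost by intermolecular esterification or dimerisation. The fallback leaves at 23 and rejoins at 25; it separates ketene capture from ring closure. Ketone 23 is heated in toluene containing methanol (sealed tube, 140 °C) so that the ketene is trapped by the external alcohol whatever its geometry, giving methyl ester F5. Catalytic p-TsOH in toluene at 80 °C should then lactonise F5 to 25.

Step 10. The ester enolate 17 may expel silanolate by β-elimination to give the 2-enoate, or 18 may hydrolyse on work-up. The fallback leaves at 15 and rejoins at 18; it enolises the unprotected hydroxy ester instead. Double deprotonation of 15 with LiN(i-Pr)2 (2.2 equiv, THF, −78 to −30 °C) gives alkoxide–enolate dianion F6, of the kind used in Fráter–Seebach alkylations, in which oxide is too poor a leaving group to be expelled. Silylation of both oxygens in the same flask (TBSCl, HMPA, −78 °C to rt) should deliver 18 without passing through 16.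

Further compounds

F1 | step 11 | (3R,9E)-3-{[tert-butyl(dimethyl)silyl]oxy}octadec-9-enoic acid | CCCCCCCC/C=C/CCCCC[C@@H](O[Si](C)(C)C(C)(C)C)CC(=O)O
F2 | step 11 | 1,3-dioxoisoindolin-2-yl (3R,9E)-3-{[tert-butyl(dimethyl)silyl]oxy}octadec-9-enoate | CCCCCCCC/C=C/CCCCC[C@@H](O[Si](C)(C)C(C)(C)C)CC(=O)ON1C(=O)c2ccccc2C1=O
F3 | step 11 | methyl 2-[(2R,8E)-2-{[tert-butyl(dimethyl)silyl]oxy}heptadec-8-en-1-yl]-6-methoxybenzoate | CCCCCCCC/C=C/CCCCC[C@@H](O[Si](C)(C)C(C)(C)C)Cc1cccc(OC)c1C(=O)OC
F4 | step 11 | tetrabutylammonium (2R,8E)-1-[3-methoxy-2-(methoxycarbonyl)phenyl]heptadec-8-en-2-olate | CCCCCCCC/C=C/CCCCC[C@@H]([O-])Cc1cccc(OC)c1C(=O)OC.CCCC[N+](CCCC)(CCCC)CCCC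
F5 | step 13 | methyl 2-[(2R,8E)-2-hydroxyheptadec-8-en-1-yl]-6-methoxybenzoate | CCCCCCCC/C=C/CCCCC[C@@H](O)Cc1cccc(OC)c1C(=O)OC
F6 | step 10 | dilithium (3R,9E)-1-methoxyoctadeca-1,9-diene-1,3-bis(olate) | CCCCCCCC/C=C/CCCCC[C@@H](O[Li])C=C(OC)O[Li]
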